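The data were generated by integration for an exercise.

The trap in repeating this run is to treat the first nucleophile, 80.0 mM against 16 mM of starting material, as a bystander whose timing cannot matter. I kept a ledger of the starting material, the limiting reagent, in percent of its charge.

common to all: gas 1.8 mM (held)
- beta: starting material 16 mM; first nucleophile 80 mM; run made earlier
- alpha: starting material 24 mM; first nucleophile 80 mM; run made earlier
- blue: starting material 16 mM; first nucleophile 80.0 mM (fed, over 2.5 d); all else is in the flask from the start; the feed brings no volume worth counting; time 3.0 d
- ochre: starting material 16 mM; first nucleophile 80.0 mM; everything together at the start; time 3.0 d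
- green: starting material 16 mM (fed, over 2.5 d); first nucleophile 80.0 mM; all else is in the flask from the start; the feed brings no volume worth counting; time 3.0 d

| run | time / h | target / % | starting material / % |
|---|---|---|---|
| beta | 3.00 | 10.4 | 82.7 |
| beta | 5.00 | 15.2 | 70.4 |
| beta | 8.00 | 20.2 | 60.4 |
| beta | 12.0 | 23.5 | 47.3 |
| beta | 20.0 | 33.7 | 28.7 |
| beta | 30.0 | 37.7 | 16.7 |
| beta | 40.0 | 40.3 | 7.6 |
| alpha | 0.417 | 0.2 | 98.1 |
| alpha | 1.00 | 2.5 | 93.3 |
| alpha | 2.00 | 5.9 | 88.0 |
| alpha | 3.00 | 9.5 | 82.9 |
| alpha | 4.00 | 11.9 | 79.3 |
| alpha | 6.00 | 14.9 | 67.0 |
| alpha | 8.00 | 19.2 | 61.1 |

(each reading ± 1 percentage point)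

- what is said of target includes crystals
- crystals is a solid; its amount is given per volume of the solution
- at the start none of second nucleophile is dissolved
- reactions considered so far: starting material <-> intermediate; first nucleophile + intermediate -> target; second nucleophile + intermediate -> other capture product; crystals <-> target; gas <-> second nucleophile; target <-> isomer of the product

1. the flask with the highest amount of target, in percent of the starting material charged ("all alike" if they lie within 1.5 percentage points) (blue / ochre / green / all alike)
2. final target, as a percentage of the starting material charged, in blue
3. final target, as a percentage of the starting material charged, in ochre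
4. final target, as a percentage of the starting material charged, in green

1. Unreacted entry. The beta run kept 7.6 % at 40.0 h, so I read a first-order constant k of 0.0644 h⁻¹. On that reading ochre keeps 0.967 % at 3.0 d, and green, still digesting its feed, keeps 11.7 %.

2. Target entry. At that beta reading, target stood at 40.3 %, so the share of reacted starting material that became target was 43.6 %. The alpha run's last reading gave 49.4 %, but I kept the later beta value for these long flasks.

3. The rule. Each starting material that reacts takes at most one first nucleophile, so by that reading beta had spent no more than about 14.8 mM of it, less than its 80 mM, and as an approximation I held c(first nucleophile) at the charge. Writing the share as c/(c + K), I defined K as the even-split concentration, the c(first nucleophile) at which target and all other fates share equally: 103 mM.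

4. Closing the books. Ochre and green both stand near the charge, so the share times what reacted gives 43.2 % for ochre and 38.5 % for green. In blue, the mean reaction time 1/k is shorter than the feed, so I took c(first nucleophile) at that moment, 20.7 mM, which gives 16.7 %.

The forecast named ochre, with 15.5 % for blue, 42 % for ochre and 36 % for green, each below my figure. Its ground for blue was “most ionisation happens while first nucleophile is scarce”.

The flasks gave 18.9 % for blue, 43.5 % for ochre and 37.1 % for green, so ochre came highest and the forecast held.

    starting material ⇌ intermediate (K = 0.0120, k = 0.239 h⁻¹)
    first nucleophile + intermediate → target (k = 51.9 L mol⁻¹ h⁻¹)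
    second nucleophile + intermediate → other capture product (k = 1800 L mol⁻¹ h⁻¹)
    crystals ⇌ target, rate k4*(cs4 - [target]) while solid is left; crystals form when [target] > cs4 (solubility = 3.80 mM, k = 0.144 h⁻¹)
    gas ⇌ second nucleophile, rate k5*(csat - [second nucleophile]) (kL = 8.33 h⁻¹)
    target ⇌ isomer of the product (K = 0.450, k = 0.0302 h⁻¹)

Ochre ended with 11.1 % of isomer of the product beside 44.2 % of other capture product, and K books both as not target. With ochre's actual 1.16 % of starting material left, K gives 43.2 %. For the neighbour of ochre with 200 mM of first nucleophile, K gives a share of 66.0 %, and the computed flask holds 64.8 %.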